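The rate constants were drawn at random within sensible limits; the rest is arithmetic.

I started with the easy thing, the time one round of the catalyst takes in this flask.

substrate 10 mM; partner 10.0 mM; free catalyst 1.5 mM; time 6.0 min

    partner + free catalyst → catalyst intermediate A (k1 = 33 /M/s)
    catalyst intermediate A → catalyst intermediate B (k2 = 23 /s)
    substrate + catalyst intermediate B → catalyst intermediate C (k3 = 130 /M/s)
    catalyst intermediate C → by-product + catalyst intermediate D (k4 = 0.84 /s)
    catalyst intermediate D → free catalyst + target (k5 = 50 /s)
    2 catalyst intermediate D → spent catalyst (k6 = 23 /M/s)
    substrate + target → side product (k7 = 7.3 /M/s)

- a species is counted by the substrate in it: one spent catalyst or side product counts as two
- two of one species on the left: rate k times its square, two consumed each time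
- the reaction counts as stopped when no species that holds the substrate changes by six tenths of a point or more over the second half of the time
- run time (flask): 6.0 min

- which holds at 6.0 min: what has brought the reaction to rest, or that it has not come to rest (forward and back rates have come level / all of the substrate has reacted / it is still moving / the partner has run out first / no working catalyst is left)
- part of the substrate gone at 6.0 min
- the target standing at 6.0 min, as a percentage of the substrate charged
- the side product standing at 6.0 min, as a percentage of the substrate charged

The first line makes free catalyst wait 3.03 s for partner at its charged amount, and that wait is longer than any other in the round. So I froze partner and substrate at their charges, which they do not keep, and added the five waits to get a round time of 5.05 s. The charged catalyst then makes target at 0.297 mM/s.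

I dropped the pairing of catalyst intermediate D: at the 0.00594 mM that I reckoned for it at that output, the pairing runs far slower than the release.

But the last line lets substrate eat target. The target level at which that step eats target as fast as the round makes it, with substrate frozen and taken as a share of the substrate charged, came to 40.7 %; I called it the balance level.

At that output the round needs 0.561 min for the substrate, less than the 6.0 min allowed. The side step spends substrate without spending partner, so I expected substrate to go first. I committed to target near 40.7 % and side product, counted double, at the remaining 59.3 %.

The forecast said all of the substrate has reacted, with 100 % gone, target 48 % and side product 52 %, calling the side step “comparable to turnover once target builds up”. Its target stood higher than mine.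

The flask gave all of the substrate has reacted, with 100 % gone, target 45.6 % and side product 54.4 %. In this flask substrate was the limiting reagent, with 0 % of its charge left against 12 % of the partner's at 6.00 min. The target lay 4.9 percentage points above my balance level and 2.4 points below the forecast. In the neighbouring flask with 25 mM of partner, the partner's wait shrinks to 1.21 s, the round time to 3.24 s, and the balance level rises to 63.5 %. That neighbouring flask ended with side product at 39.6 % and target at 60.4 %.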